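**Retrosynthetic overview**
- The target is apigenin joined at C6 to C8 of umbelliferone. The last disconnection is cleavage of three acetals: two MOM ethers and one O5–CH2–O7' bridge.
- The key disconnection is the C6–C8' biaryl bond, made by a new tether-directed intramolecular Pd-catalysed C–H arylation that closes a temporary seven-membered 1,3-dioxepine.
- The tether is a mixed diaryl formal, made from the chloromethyl ether of 8-iodoumbelliferone and the chelated 5-OH of 7,4'-di-MOM-apigenin.
- The coumarin and flavone rings are bought intact (umbelliferone, apigenin). The only ring formed is the dioxepine, which is opened again in the last step.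

Assumption: the target SMILES has no stereodescriptor and the only possible stereo element is the C6–C8' biaryl axis, so the compound is made exactly as drawn, with no axis configuration set.

**Step 1**
Reactants: 1 umbelliferone (7-hydroxy-2H-chromen-2-one)
Product: 2 7-hydroxy-8-iodo-2H-chromen-2-one
Conditions: I2 (1.0 equiv), KI, 20% aq. NH3, 0 °C to rt; acidic work-up
Reagents that add atoms: iodine, II
Why: Electrophilic aromatic iodination of the phenoxide goes to C8, the position between the phenoxide and the ring oxygen that is the most nucleophilic site of umbelliferone; no stereocentre is formed.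

**Step 2**
Reactants: 2 7-hydroxy-8-iodo-2H-chromen-2-one
Product: 3 8-iodo-7-[(methylsulfanyl)methoxy]-2H-chromen-2-one
Conditions: NaH (1.1 equiv), ClCH2SMe (1.2 equiv), NaI (0.1 equiv), DMF, 0 °C to rt
Reagents that add atoms: chloromethyl methyl sulfide, CSCCl
Why: Williamson ether synthesis of the acidic coumarin phenoxide with the iodide-activated chloromethyl sulfide gives the methylthiomethyl ether without touching the lactone or the aryl iodide.

**Step 3**
Reactants: 4 apigenin (5,7-dihydroxy-2-(4-hydroxyphenyl)-4H-chromen-4-one)
Product: 5 5-hydroxy-7-(methoxymethoxy)-2-[4-(methoxymethoxy)phenyl]-4H-chromen-4-one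
Conditions: MOMCl (2.3 equiv), K2CO3 (3 equiv), acetone, reflux
Reagents that add atoms: chloromethyl methyl ether, COCCl
Why: Williamson-type MOM protection takes the acidic 7-OH and 4'-OH, while the 5-OH, hydrogen-bonded to the C4 carbonyl, stays free under carbonate.

**Step 4**
Reactants: 3 8-iodo-7-[(methylsulfanyl)methoxy]-2H-chromen-2-one
Product: 6 7-(chloromethoxy)-8-iodo-2H-chromen-2-one
Conditions: SO2Cl2 (1.0 equiv), CH2Cl2, 0 °C, 20 min; evaporate, use crude at once
Reagents that add atoms: sulfuryl chloride, O=S(=O)(Cl)Cl
Why: Chlorinolysis of the O,S-acetal (S-chlorination, then Pummerer-type loss of MeSCl through the aryloxy-carbenium ion) gives the aryl chloromethyl ether, because sulfur reacts far faster than the electron-poor iodocoumarin ring.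

**Step 5**
Reactants: 5 5-hydroxy-7-(methoxymethoxy)-2-[4-(methoxymethoxy)phenyl]-4H-chromen-4-one; 6 7-(chloromethoxy)-8-iodo-2H-chromen-2-one
Product: 7 5-{[(8-iodo-2-oxo-2H-chromen-7-yl)oxy]methoxy}-7-(methoxymethoxy)-2-[4-(methoxymethoxy)phenyl]-4H-chromen-4-one
Conditions: NaH (1.2 equiv), DMF, 0 °C; then 6 (1.2 equiv) in THF, 0 °C to rt
Reagents that add atoms: none
Why: Williamson alkylation of the sodium 5-phenoxide with the alpha-chloro ether, an electrophile as reactive as MOMCl (which is known to alkylate chelated flavone 5-OH groups), gives the mixed diaryl formal.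

**Step 6**
Reactants: 7 5-{[(8-iodo-2-oxo-2H-chromen-7-yl)oxy]methoxy}-7-(methoxymethoxy)-2-[4-(methoxymethoxy)phenyl]-4H-chromen-4-one
Product: 8 bridged biaryl: 7-(methoxymethoxy)-2-[4-(methoxymethoxy)phenyl]-4H-chromen-4-one bonded at C6 to C8 of 2H-chromen-2-one, with flavone O5 and coumarin O7 joined by one CH2 (seven-membered 1,3-dioxepine ring)
Conditions: Pd(OAc)2 (10 mol%), PCy3·HBF4 (20 mol%), PivOH (30 mol%), Ag2CO3 (1.5 equiv), DMA, 110 °C, 0.01 M
Reagents that add atoms: none
Why: Proposed new method: a traceless one-carbon acetal tether turns an unselective, tetra-ortho-substituted intermolecular biaryl coupling into a ring closure, in that zerovalent palladium inserts into the coumarin C8–I bond, Ag2CO3 removes iodide to leave an aryl palladium pivalate (divalent palladium), the only C–H within reach of the O5–CH2–O7' tether is flavone C6–H (C4a on the other side of O5 has no hydrogen and C8 is out of reach), concerted metalation–deprotonation at this doubly oxygen-flanked position gives an eight-membered diaryl palladacycle, and reductive elimination closes the seven-membered dioxepine with the C6–C8' bond; the closest known reaction type is pivalate-assisted intramolecular direct arylation of aryl halides closing six- and seven-membered biaryl ether rings (Fagnou-type), together with the ester-tether (Bringmann lactone) concept for hindered biaryls.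

**Step 7**
Reactants: 8 bridged biaryl with the O5–CH2–O7' dioxepine and two MOM ethers
Product: 9 5,7-dihydroxy-6-(7-hydroxy-2-oxo-2H-chromen-8-yl)-2-(4-hydroxyphenyl)-4H-chromen-4-one (target)
Conditions: BCl3 (1 M in CH2Cl2, 8 equiv), CH2Cl2, −78 °C to 0 °C; then H2O/THF, rt
Reagents that add atoms: none
Why: Lewis-acid acetal cleavage, in which BCl3 chelated between the C4 carbonyl and O5 breaks the O5–CH2 bond as in selective 5-O-dealkylation of flavones and also removes both MOM ethers, aqueous work-up hydrolyses the boron aryloxides and the residual chloromethyl ether to the four free phenols, and the low temperature avoids Wessely–Moser isomerisation of ring A to the 8-linked isomer.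

**Compound list**
1 | umbelliferone (7-hydroxy-2H-chromen-2-one) | O=c1ccc2ccc(O)cc2o1 | starting material
2 | 7-hydroxy-8-iodo-2H-chromen-2-one | O=c1ccc2ccc(O)c(I)c2o1 | intermediate
3 | 8-iodo-7-[(methylsulfanyl)methoxy]-2H-chromen-2-one | CSCOc1ccc2ccc(=O)oc2c1I | intermediate
4 | apigenin (5,7-dihydroxy-2-(4-hydroxyphenyl)-4H-chromen-4-one) | O=c1cc(-c2ccc(O)cc2)oc2cc(O)cc(O)c12 | starting material
5 | 5-hydroxy-7-(methoxymethoxy)-2-[4-(methoxymethoxy)phenyl]-4H-chromen-4-one | COCOc1ccc(cc1)-c1cc(=O)c2c(O)cc(OCOC)cc2o1 | intermediate
6 | 7-(chloromethoxy)-8-iodo-2H-chromen-2-one | ClCOc1ccc2ccc(=O)oc2c1I | intermediate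
7 | 5-{[(8-iodo-2-oxo-2H-chromen-7-yl)oxy]methoxy}-7-(methoxymethoxy)-2-[4-(methoxymethoxy)phenyl]-4H-chromen-4-one | COCOc1ccc(cc1)-c1cc(=O)c2c(OCOc3ccc4ccc(=O)oc4c3I)cc(OCOC)cc2o1 | intermediate
8 | bridged biaryl: flavone C6 bonded to coumarin C8, flavone O5 and coumarin O7 joined by CH2 (seven-membered 1,3-dioxepine), 7-OMOM and 4'-OMOM kept | COCOc1ccc(cc1)-c1cc(=O)c2c3OCOc4ccc5ccc(=O)oc5c4-c3c(OCOC)cc2o1 | intermediate
9 | 5,7-dihydroxy-6-(7-hydroxy-2-oxo-2H-chromen-8-yl)-2-(4-hydroxyphenyl)-4H-chromen-4-one | O=c1ccc2ccc(O)c(-c3c(O)cc4oc(-c5ccc(O)cc5)cc(=O)c4c3O)c2o1 | target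

**Totals**
Total step count: 7. Longest linear sequence: 6 steps (steps 1, 2, 4, 5, 6, 7 from umbelliferone).

**Three steps most likely to fail**

Step 6 (the proposed new method). The risks are protodeiodination, oligomers from intermolecular arylation, or no C–H cleavage at the crowded C6 position. The fallback uses known chemistry. It sets out from 5 and comes back to the route at 8. Iodination of 5 with BnMe3N·ICl2 and CaCO3 in CH2Cl2/MeOH at rt, where the free chelated 5-OH steers the electrophile to C6, gives 5-hydroxy-6-iodo-7-(methoxymethoxy)-2-[4-(methoxymethoxy)phenyl]-4H-chromen-4-one F1. O-alkylation of its sodium phenoxide with 6 (NaH, DMF, as in step 5) gives 6-iodo-5-{[(8-iodo-2-oxo-2H-chromen-7-yl)oxy]methoxy}-7-(methoxymethoxy)-2-[4-(methoxymethoxy)phenyl]-4H-chromen-4-one F2. An intramolecular Stille–Kelly reductive coupling of the two aryl iodides (Pd(PPh3)4, Me3SnSnMe3, dioxane, 100 °C) then closes the same dioxepine and gives 8, which goes on through step 7.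

Step 5 (mixed formal from the crude chloromethyl ether and the chelated, hindered 5-OH). The risks are hydrolysis of 6 and sluggish alkylation. The fallback reverses the roles of the two partners. It sets out from 5 and comes back at 7. The sodium phenoxide of 5 (NaH, DMF) is treated with a large excess of BrCH2Cl to give 5-(chloromethoxy)-7-(methoxymethoxy)-2-[4-(methoxymethoxy)phenyl]-4H-chromen-4-one F3, where the hindered phenoxide disfavours the symmetrical formal. The unhindered and more acidic phenol 2 (K2CO3, DMF, rt) then displaces the chloride of F3 and gives 7.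

Step 7 (one-pot BCl3 cleavage of three acetals). The risks are Friedel–Crafts chloromethylation of ring A by the chloromethyl ethers set free, and incomplete opening of the diaryl formal. The fallback stages the deprotection and traps the one-carbon units with soft nucleophiles. It sets out from 8 and comes back at 9. Treatment of 8 with 2 M HCl in MeOH/THF at 45 °C removes only the two MOM groups and gives the bridged diol, 7-hydroxy-2-(4-hydroxyphenyl)flavone bonded at C6 to C8 of coumarin with the O5–CH2–O7' bridge intact F4. Push–pull cleavage of the bridge with AlCl3 and EtSH in CH2Cl2 at 0 °C, a known method for methylenedioxy groups, carries the methylene off as a dithioacetal and gives 9.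

**Further compounds**
F1 | step 6 | 5-hydroxy-6-iodo-7-(methoxymethoxy)-2-[4-(methoxymethoxy)phenyl]-4H-chromen-4-one | COCOc1ccc(cc1)-c1cc(=O)c2c(O)c(I)c(OCOC)cc2o1
F2 | step 6 | 6-iodo-5-{[(8-iodo-2-oxo-2H-chromen-7-yl)oxy]methoxy}-7-(methoxymethoxy)-2-[4-(methoxymethoxy)phenyl]-4H-chromen-4-one | COCOc1ccc(cc1)-c1cc(=O)c2c(OCOc3ccc4ccc(=O)oc4c3I)c(I)c(OCOC)cc2o1
F3 | step 5 | 5-(chloromethoxy)-7-(methoxymethoxy)-2-[4-(methoxymethoxy)phenyl]-4H-chromen-4-one | COCOc1ccc(cc1)-c1cc(=O)c2c(OCCl)cc(OCOC)cc2o1
F4 | step 7 | bridged diol: 7-hydroxy-2-(4-hydroxyphenyl)flavone bonded at C6 to C8 of coumarin, flavone O5 and coumarin O7 joined by CH2 | Oc1ccc(cc1)-c1cc(=O)c2c3OCOc4ccc5ccc(=O)oc5c4-c3c(O)cc2o1
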